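**Plan**

- Retrosynthesis: the epoxide C5–O bond is cut first, back to a C4 alcohol and a C5 mesylate of opposite configuration. Then come the ring bond C5–C6 (vinylogous aldol), C7–C8 (Ni/Cr coupling), C11–C13 (Stille), the two ester C–O bonds and C1–C10 (crotylboration).
- Enabling feature: the carbocycle is numbered C1 (CHOH), C2, C3, C4 (C–CH3, epoxide), C5 (epoxide CH), C6 (lactone O–CH), C7, C8 (tiglate), C9, C10 (CH–CH3); the lactone carbons are C11 (bearing C13H2OAc) and C12 (C=O). C6 is the γ-carbon of the C12(=O)–C11=C7 butenolide and C5 its oxygenated neighbour, while C4 holds a tertiary oxygen that can chelate and later become the epoxide oxygen.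
- Forward order: (R)-linalool gives the C1–C5 chain (C4 PMB ether, vinyl group as latent C5 aldehyde), and crotylboration adds C10, C9 and C8. The butenolide ring (from mucobromic acid) is attached at C7–C8 and given its tiglate and acetoxymethyl group. The ten-membered ring then closes at C5–C6, and the oxirane ring is made last.
- Stereochemistry: C4 comes from (R)-linalool, C1 and C10 from a catalyst-controlled anti crotylboration, and C8 from a CBS reduction. C5 and C6 come from the chelation-controlled, threo-selective ring closure, and C5 is inverted in the epoxide closure.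

Key step: step 16

Assumption: commercial (R)-(−)-linalool of high enantiomeric purity is used, and C1–C13 always mean the positions defined above, whatever the nomenclature numbering of an intermediate.

**Route**

Step 1
Reactants: 1 (R)-linalool
Product: 2 (R)-linalyl 4-methoxybenzyl ether
Conditions: NaH, 4-methoxybenzyl chloride, n-Bu4NI (cat.), THF/DMF, 0 → 50 °C
Reagents that add atoms: 4-methoxybenzyl chloride (COc1ccc(CCl)cc1)
Why: Williamson etherification of the tertiary sodium alkoxide with the benzylic iodide formed in situ should give the ether; no bond to C4 is broken, so the chiral-pool centre is kept.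

Step 2
Reactants: 2 PMB ether
Product: 3 6,7-epoxide of 2 (both epimers at the oxirane CH)
Conditions: mCPBA, CH2Cl2, 0 °C
Reagents that add atoms: 3-chloroperbenzoic acid (O=C(OO)c1cccc(Cl)c1)
Why: Prilezhaev epoxidation is electrophilic and should select the electron-rich trisubstituted alkene over the vinyl group next to the ether oxygen; the new centre is destroyed in step 3.

Step 3
Reactants: 3 epoxide
Product: 5 (4R)-4-[(4-methoxybenzyl)oxy]-4-methylhex-5-enal, via glycol 4 (not isolated)
Conditions: H5IO6, THF/H2O, 0 °C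
Reagents that add atoms: none
Why: periodic acid should open the epoxide to the glycol and cleave it (Malaprade glycol cleavage) to the C1 aldehyde and acetone, the usual degradation of a prenyl terminus, leaving the vinyl group and the PMB ether alone.

Step 4
Reactants: 5 aldehyde; 6 (E)-crotylboronic acid pinacol ester
Product: 7 (3R,4S,7R)-7-[(4-methoxybenzyl)oxy]-3,7-dimethylnona-1,8-dien-4-ol (1S,10R, 1,10-anti)
Conditions: (R)-3,3′-bis(2,4,6-triisopropylphenyl)-1,1′-binaphthyl-2,2′-diyl hydrogen phosphate [(R)-TRIP, 5 mol %], 4 Å MS, toluene, −30 °C; aqueous work-up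
Reagents that add atoms: none
Why: chiral phosphoric acid-catalysed crotylboration through a chair Zimmerman–Traxler transition state, in which the (E)-crotyl geometry should give the 1,10-anti relationship and the (R)-catalyst should direct addition to the Re face of the aldehyde (1S,10R); the remote C4 centre has no say, and a minor diastereomer would be separable.

Step 5
Reactants: 7 homoallylic alcohol
Product: 8 triethylsilyl ether of 7
Conditions: TESCl, imidazole, DMF, 0 °C → rt
Reagents that add atoms: chlorotriethylsilane (CC[Si](Cl)(CC)CC)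
Why: standard silylation of a secondary alcohol, which also prevents lactol formation once C8 becomes an aldehyde.

Step 6
Reactants: 8 silyl ether
Product: 10 (3R,4S,7R)-7-[(4-methoxybenzyl)oxy]-3,7-dimethyl-4-[(triethylsilyl)oxy]non-8-en-1-ol, via alkylborane 9 (not isolated)
Conditions: (c-C6H11)2BH (from cyclohexene and BH3·SMe2), THF, 0 °C; then NaOH, H2O2, 0 °C → rt
Reagents that add atoms: hydrogen peroxide (OO)
Why: anti-Markovnikov hydroboration–oxidation with a bulky dialkylborane should pick the vinyl group on the tertiary carbon C10 over the vinyl group on the fully substituted, oxygen-bearing C4, which is both more hindered and inductively deactivated.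

Step 7
Reactants: 10 primary alcohol
Product: 11 (3R,4S,7R)-7-[(4-methoxybenzyl)oxy]-3,7-dimethyl-4-[(triethylsilyl)oxy]non-8-enal
Conditions: Dess–Martin periodinane, CH2Cl2, 0 °C → rt
Reagents that add atoms: none
Why: Dess–Martin oxidation of a primary alcohol; C10 is β to the new carbonyl group and cannot epimerise.

Step 8
Reactants: 12 mucobromic acid
Product: 13 3,4-dibromofuran-2(5H)-one
Conditions: NaBH4, MeOH, 0 °C; then H2SO4
Reagents that add atoms: none
Why: borohydride reduction of the open-chain aldehyde tautomer followed by acid-induced relactonisation is the established way to this furanone.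

Step 9
Reactants: 11 aldehyde; 13 3,4-dibromofuran-2(5H)-one
Product: 14 C7–C8 coupled carbinol (both C8 epimers)
Conditions: CrCl2 (4 equiv), NiCl2 (2 mol %), DMF, rt, excess 13
Reagents that add atoms: none
Why: Nozaki–Hiyama–Kishi coupling, in which zerovalent nickel should insert into the more electrophilic C4–Br bond of 13 (a vinylogous acyl bromide) and the alkenylchromium species should add only to the aldehyde; C8 is formed without control and is set in steps 10 and 11.

Step 10
Reactants: 14 carbinol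
Product: 15 C8 ketone
Conditions: Dess–Martin periodinane, CH2Cl2, 0 °C → rt
Reagents that add atoms: none
Why: Dess–Martin oxidation of a secondary allylic alcohol under non-basic conditions, so that the acidic C6 methylene of the acylbutenolide is not disturbed.

Step 11
Reactants: 15 ketone
Product: 16 (8S)-alcohol
Conditions: (R)-2-methyl-CBS-oxazaborolidine (0.5 equiv), catecholborane, toluene, −78 °C; MeOH, aqueous work-up
Reagents that add atoms: none
Why: Corey–Bakshi–Shibata reduction, in which the tetrasubstituted butenolide alkenyl group acts as the large and C9H2 as the small substituent, so that the (R)-oxazaborolidine should give the 8S alcohol; catecholborane is chosen because it does not hydroborate the vinyl group at low temperature.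

Step 12
Reactants: 16 alcohol; 17 tiglic acid
Product: 19 C8 tiglate of the bromobutenolide, via mixed anhydride 18 (not isolated)
Conditions: 17, 2,4,6-trichlorobenzoyl chloride, Et3N, THF, rt; then 16, DMAP, toluene, rt
Reagents that add atoms: none
Why: Yamaguchi esterification acylates hindered secondary alcohols through the mixed anhydride and the acylpyridinium ion; the C8–O bond is not broken, so the configuration is kept, and the (E)-tiglate is the stable alkene isomer.

Step 13
Reactants: 19 bromide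
Product: 20 C13 alcohol (11-hydroxymethyl butenolide)
Conditions: Bu3SnCH2OH, Pd(PPh3)4 (10 mol %), dioxane, 90 °C
Reagents that add atoms: (tributylstannyl)methanol (CCCC[Sn](CO)(CCCC)CCCC)
Why: Stille coupling of the α-bromo enoate with the hydroxymethyl stannane; oxidative addition of zerovalent palladium into the activated C11–Br bond should be faster than ionisation of the hindered, electron-poor allylic tiglate.

Step 14
Reactants: 20 alcohol
Product: 21 C13 acetate
Conditions: Ac2O, pyridine, DMAP (cat.), CH2Cl2, 0 °C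
Reagents that add atoms: acetic anhydride (CC(=O)OC(C)=O)
Why: standard acetylation of a primary allylic alcohol.

Step 15
Reactants: 21 vinyl compound
Product: 23 seco aldehyde (C5 aldehyde), via glycol 22 (not isolated)
Conditions: OsO4 (2 mol %), NaIO4, 2,6-lutidine, dioxane/H2O, rt
Reagents that add atoms: osmium tetroxide (O=[Os](=O)(=O)=O), which transfers the oxygen; sodium periodate ([Na+].[O-]I(=O)(=O)=O), which replenishes it
Why: Lemieux–Johnson oxidation, in which OsO4 should dihydroxylate the only isolated alkene faster than the electron-poor tiglate and the tetrasubstituted butenolide, and periodate cleaves the glycol; the aldehyde has no α-hydrogen, so C4 is safe.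

Step 16
Reactants: 23 seco aldehyde
Product: 25 ten-membered C5 alcohol (1S,4R,5R,6S,8S,10R), via silyloxyfuran 24 (not isolated)
Conditions: TIPSOTf (1.1 equiv), Et3N (2.5 equiv), CH2Cl2, 0 °C; then slow addition (syringe pump) to MgBr2·OEt2 (5 equiv), CH2Cl2, −40 → 0 °C, final concentration about 1 mM; aq. NH4Cl
Reagents that add atoms: none
Why: Proposed new method: O-silylation of the lactone carbonyl and removal of a C6 proton by Et3N turn the butenolide into the aromatic 2-silyloxyfuran 24, whose γ-carbon C6 adds in an open transition state to the C5 aldehyde held in a five-membered magnesium chelate between the aldehyde oxygen and the C4 PMB ether oxygen, after which loss of silicon from the oxocarbenium ion restores the butenolide. The closest known reaction type is the intermolecular Lewis acid-mediated vinylogous Mukaiyama aldol addition of 2-silyloxyfurans to α-alkoxy aldehydes under chelation control; closing a ten-membered carbocycle in this way has no direct precedent. The ten-membered ring (C1–C10) closes by exo attack on the aldehyde carbonyl (10-exo-trig), the nucleophilic C6=C7 bond of the furan ending up inside the new ring. C5 is controlled by the Cram chelate, attack past the small C4 methyl group and not past the C3 chain giving 5R (4,5-syn), the configuration needed for the later inversion; C6 is controlled by the synclinal open transition state usual for silyloxyfurans, which gives the 5,6-syn (threo) adduct and hence 6S. The step needs γ- over α-attack (secured by the fully substituted C11 and the regained conjugation), cyclisation over oligomerisation (secured by slow addition at high dilution) and chelate-promoted over silyl triflate-promoted addition (secured by keeping Et3N in excess over TIPSOTf until MgBr2·OEt2 is met); the aldehyde has no α-hydrogen and cannot enolise itself.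

Step 17
Reactants: 25 alcohol
Product: 26 C5 mesylate
Conditions: Ms2O, pyridine, DMAP (cat.), CH2Cl2, 0 °C
Reagents that add atoms: methanesulfonic anhydride (CS(=O)(=O)OS(C)(=O)=O)
Why: O-sulfonylation with pyridine as a weak base keeps the C5 configuration and should not deprotonate C6.

Step 18
Reactants: 26 mesylate
Product: 27 C4 alcohol, C5 mesylate
Conditions: DDQ, CH2Cl2/pH 7 buffer, 0 °C → rt
Reagents that add atoms: none
Why: oxidative PMB ether cleavage by DDQ (benzylic hydride abstraction, hydrolysis of the oxocarbenium ion); with C5 already sulfonylated no p-methoxybenzylidene acetal can form, and silyl ether, esters and mesylate are inert.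

Step 19
Reactants: 27 hydroxy mesylate
Product: 28 4,5-epoxide, C1 triethylsilyl ether (1S,4R,5S,6S,8S,10R)
Conditions: NaN(SiMe3)2 (1.05 equiv), THF, −78 → −20 °C
Reagents that add atoms: none
Why: intramolecular Williamson reaction (3-exo-tet), in which the C4 alkoxide displaces the C5 mesylate from the rear and so inverts C5 from R to S while C4 is untouched; one equivalent of a hindered amide base at low temperature should remove the O–H proton faster than the C6–H proton.

Step 20
Reactants: 28 silyl ether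
Product: 29 target, (1S,4R,5S,6S,8S,10R)-13-acetoxy-4,5-epoxy-1-hydroxy-8-[(E)-2-methylbut-2-enoyloxy]germacr-7(11)-en-12,6-olide
Conditions: HF·pyridine, pyridine, THF, 0 °C
Reagents that add atoms: none
Why: fluoride cleavage of the triethylsilyl ether, buffered with pyridine, should leave the epoxide, both esters and the butenolide untouched.

**Compound list**

1 | (R)-linalool, (3R)-3,7-dimethylocta-1,6-dien-3-ol | C=C[C@](C)(O)CCC=C(C)C | starting material
2 | 1-({[(3R)-3,7-dimethylocta-1,6-dien-3-yl]oxy}methyl)-4-methoxybenzene | C=C[C@](C)(OCc1ccc(OC)cc1)CCC=C(C)C | intermediate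
3 | 3-{(3R)-3-[(4-methoxybenzyl)oxy]-3-methylpent-4-en-1-yl}-2,2-dimethyloxirane (both epimers at the oxirane CH) | C=C[C@](C)(OCc1ccc(OC)cc1)CCC1OC1(C)C | intermediate
4 | (6R)-6-[(4-methoxybenzyl)oxy]-2,6-dimethyloct-7-ene-2,3-diol (both C3 epimers) | C=C[C@](C)(OCc1ccc(OC)cc1)CCC(O)C(C)(C)O | intermediate
5 | (4R)-4-[(4-methoxybenzyl)oxy]-4-methylhex-5-enal | C=C[C@](C)(OCc1ccc(OC)cc1)CCC=O | intermediate
6 | (E)-crotylboronic acid pinacol ester, 2-[(2E)-but-2-en-1-yl]-4,4,5,5-tetramethyl-1,3,2-dioxaborolane | C/C=C/CB1OC(C)(C)C(C)(C)O1 | starting material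
7 | (3R,4S,7R)-7-[(4-methoxybenzyl)oxy]-3,7-dimethylnona-1,8-dien-4-ol | C=C[C@@H](C)[C@@H](O)CC[C@@](C)(OCc1ccc(OC)cc1)C=C | intermediate
8 | triethyl{[(3R,4S,7R)-7-[(4-methoxybenzyl)oxy]-3,7-dimethylnona-1,8-dien-4-yl]oxy}silane | C=C[C@@H](C)[C@@H](O[Si](CC)(CC)CC)CC[C@@](C)(OCc1ccc(OC)cc1)C=C | intermediate
9 | dicyclohexyl{(3R,4S,7R)-7-[(4-methoxybenzyl)oxy]-3,7-dimethyl-4-[(triethylsilyl)oxy]non-8-en-1-yl}borane | C(C[C@@H](C)[C@@H](O[Si](CC)(CC)CC)CC[C@@](C)(OCc1ccc(OC)cc1)C=C)B(C1CCCCC1)C1CCCCC1 | intermediate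
10 | (3R,4S,7R)-7-[(4-methoxybenzyl)oxy]-3,7-dimethyl-4-[(triethylsilyl)oxy]non-8-en-1-ol | OCC[C@@H](C)[C@@H](O[Si](CC)(CC)CC)CC[C@@](C)(OCc1ccc(OC)cc1)C=C | intermediate
11 | (3R,4S,7R)-7-[(4-methoxybenzyl)oxy]-3,7-dimethyl-4-[(triethylsilyl)oxy]non-8-enal | O=CC[C@@H](C)[C@@H](O[Si](CC)(CC)CC)CC[C@@](C)(OCc1ccc(OC)cc1)C=C | intermediate
12 | mucobromic acid, 3,4-dibromo-5-hydroxyfuran-2(5H)-one | O=C1OC(O)C(Br)=C1Br | starting material
13 | 3,4-dibromofuran-2(5H)-one | O=C1OCC(Br)=C1Br | intermediate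
14 | 3-bromo-4-{(3R,4S,7R)-1-hydroxy-7-[(4-methoxybenzyl)oxy]-3,7-dimethyl-4-[(triethylsilyl)oxy]non-8-en-1-yl}furan-2(5H)-one (both epimers at C8, the carbinol carbon) | OC(C[C@@H](C)[C@@H](O[Si](CC)(CC)CC)CC[C@@](C)(OCc1ccc(OC)cc1)C=C)C1=C(Br)C(=O)OC1 | intermediate
15 | 3-bromo-4-{(3R,4S,7R)-7-[(4-methoxybenzyl)oxy]-3,7-dimethyl-4-[(triethylsilyl)oxy]non-8-enoyl}furan-2(5H)-one | O=C(C[C@@H](C)[C@@H](O[Si](CC)(CC)CC)CC[C@@](C)(OCc1ccc(OC)cc1)C=C)C1=C(Br)C(=O)OC1 | intermediate
16 | 3-bromo-4-{(1S,3R,4S,7R)-1-hydroxy-7-[(4-methoxybenzyl)oxy]-3,7-dimethyl-4-[(triethylsilyl)oxy]non-8-en-1-yl}furan-2(5H)-one | O[C@@H](C[C@@H](C)[C@@H](O[Si](CC)(CC)CC)CC[C@@](C)(OCc1ccc(OC)cc1)C=C)C1=C(Br)C(=O)OC1 | intermediate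
17 | tiglic acid, (2E)-2-methylbut-2-enoic acid | C/C=C(\C)C(=O)O | starting material
18 | (2E)-2-methylbut-2-enoic 2,4,6-trichlorobenzoic anhydride | C/C=C(\C)C(=O)OC(=O)c1c(Cl)cc(Cl)cc1Cl | intermediate
19 | (1S,3R,4S,7R)-1-(4-bromo-5-oxo-2,5-dihydrofuran-3-yl)-7-[(4-methoxybenzyl)oxy]-3,7-dimethyl-4-[(triethylsilyl)oxy]non-8-en-1-yl (2E)-2-methylbut-2-enoate | C/C=C(\C)C(=O)O[C@@H](C[C@@H](C)[C@@H](O[Si](CC)(CC)CC)CC[C@@](C)(OCc1ccc(OC)cc1)C=C)C1=C(Br)C(=O)OC1 | intermediate
20 | (1S,3R,4S,7R)-1-[4-(hydroxymethyl)-5-oxo-2,5-dihydrofuran-3-yl]-7-[(4-methoxybenzyl)oxy]-3,7-dimethyl-4-[(triethylsilyl)oxy]non-8-en-1-yl (2E)-2-methylbut-2-enoate | C/C=C(\C)C(=O)O[C@@H](C[C@@H](C)[C@@H](O[Si](CC)(CC)CC)CC[C@@](C)(OCc1ccc(OC)cc1)C=C)C1=C(CO)C(=O)OC1 | intermediate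
21 | (1S,3R,4S,7R)-1-{4-[(acetyloxy)methyl]-5-oxo-2,5-dihydrofuran-3-yl}-7-[(4-methoxybenzyl)oxy]-3,7-dimethyl-4-[(triethylsilyl)oxy]non-8-en-1-yl (2E)-2-methylbut-2-enoate | C/C=C(\C)C(=O)O[C@@H](C[C@@H](C)[C@@H](O[Si](CC)(CC)CC)CC[C@@](C)(OCc1ccc(OC)cc1)C=C)C1=C(COC(C)=O)C(=O)OC1 | intermediate
22 | (1S,3R,4S,7R)-1-{4-[(acetyloxy)methyl]-5-oxo-2,5-dihydrofuran-3-yl}-8,9-dihydroxy-7-[(4-methoxybenzyl)oxy]-3,7-dimethyl-4-[(triethylsilyl)oxy]nonyl (2E)-2-methylbut-2-enoate (both epimers at the new carbinol) | C/C=C(\C)C(=O)O[C@@H](C[C@@H](C)[C@@H](O[Si](CC)(CC)CC)CC[C@@](C)(OCc1ccc(OC)cc1)C(O)CO)C1=C(COC(C)=O)C(=O)OC1 | intermediate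
23 | (1S,3R,4S,7R)-1-{4-[(acetyloxy)methyl]-5-oxo-2,5-dihydrofuran-3-yl}-7-[(4-methoxybenzyl)oxy]-3,7-dimethyl-8-oxo-4-[(triethylsilyl)oxy]octyl (2E)-2-methylbut-2-enoate | C/C=C(\C)C(=O)O[C@@H](C[C@@H](C)[C@@H](O[Si](CC)(CC)CC)CC[C@@](C)(OCc1ccc(OC)cc1)C=O)C1=C(COC(C)=O)C(=O)OC1 | intermediate
24 | (1S,3R,4S,7R)-1-{4-[(acetyloxy)methyl]-5-[(triisopropylsilyl)oxy]furan-3-yl}-7-[(4-methoxybenzyl)oxy]-3,7-dimethyl-8-oxo-4-[(triethylsilyl)oxy]octyl (2E)-2-methylbut-2-enoate | C/C=C(\C)C(=O)O[C@@H](C[C@@H](C)[C@@H](O[Si](CC)(CC)CC)CC[C@@](C)(OCc1ccc(OC)cc1)C=O)c1coc(O[Si](C(C)C)(C(C)C)C(C)C)c1COC(C)=O | intermediate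
25 | (1S,4R,5R,6S,8S,10R)-13-acetoxy-5-hydroxy-4-[(4-methoxybenzyl)oxy]-8-[(E)-2-methylbut-2-enoyloxy]-1-[(triethylsilyl)oxy]germacr-7(11)-en-12,6-olide | C/C=C(\C)C(=O)O[C@H]1C[C@@H](C)[C@@H](O[Si](CC)(CC)CC)CC[C@@](C)(OCc2ccc(OC)cc2)[C@H](O)[C@H]2OC(=O)C(COC(C)=O)=C12 | intermediate
26 | (1S,4R,5R,6S,8S,10R)-13-acetoxy-5-(methanesulfonyloxy)-4-[(4-methoxybenzyl)oxy]-8-[(E)-2-methylbut-2-enoyloxy]-1-[(triethylsilyl)oxy]germacr-7(11)-en-12,6-olide | C/C=C(\C)C(=O)O[C@H]1C[C@@H](C)[C@@H](O[Si](CC)(CC)CC)CC[C@@](C)(OCc2ccc(OC)cc2)[C@H](OS(C)(=O)=O)[C@H]2OC(=O)C(COC(C)=O)=C12 | intermediate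
27 | (1S,4R,5R,6S,8S,10R)-13-acetoxy-4-hydroxy-5-(methanesulfonyloxy)-8-[(E)-2-methylbut-2-enoyloxy]-1-[(triethylsilyl)oxy]germacr-7(11)-en-12,6-olide | C/C=C(\C)C(=O)O[C@H]1C[C@@H](C)[C@@H](O[Si](CC)(CC)CC)CC[C@@](C)(O)[C@H](OS(C)(=O)=O)[C@H]2OC(=O)C(COC(C)=O)=C12 | intermediate
28 | (1S,4R,5S,6S,8S,10R)-13-acetoxy-4,5-epoxy-8-[(E)-2-methylbut-2-enoyloxy]-1-[(triethylsilyl)oxy]germacr-7(11)-en-12,6-olide | C/C=C(\C)C(=O)O[C@H]1C[C@@H](C)[C@@H](O[Si](CC)(CC)CC)CC[C@@]2(C)O[C@H]2[C@H]2OC(=O)C(COC(C)=O)=C12 | intermediate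
29 | (1S,4R,5S,6S,8S,10R)-13-acetoxy-4,5-epoxy-1-hydroxy-8-[(E)-2-methylbut-2-enoyloxy]germacr-7(11)-en-12,6-olide | C/C=C(\C)C(=O)O[C@H]1C[C@@H](C)[C@@H](O)CC[C@@]2(C)O[C@H]2[C@H]2OC(=O)C(COC(C)=O)=C12 | target

**Count and risks**

Total step count: 20. Longest linear sequence: 19 steps (steps 1–7 and 9–20, from (R)-linalool); step 8 is a one-step side branch.

Steps most likely to fail:

1. Step 16, the unprecedented ring closure. It may fail through intermolecular aldol addition (oligomers), through attack on the other aldehyde face or erythro addition when ring strain overrides the chelate, or through ionisation of the C13 acetate or C8 tiglate from the electron-rich silyloxyfuran. The fallback forms C5–C6 first, intermolecularly, which is known chemistry, and closes the ring at C7–C8 by an intramolecular Nozaki–Hiyama–Kishi reaction, a known route to medium rings. It sets out from alcohol 10 and furanone 13 and comes back at mesylate 26.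
   - Silylation of 10 (TESCl, imidazole) gives the bis(triethylsilyl) ether F1, and Lemieux–Johnson cleavage of its vinyl group gives the C5 aldehyde F2.
   - 13 is converted (TIPSOTf, Et3N) into 3,4-dibromo-2-(triisopropylsilyloxy)furan F3, which adds to F2 under MgBr2·OEt2 chelation control to give the threo adduct F4, with C5 and C6 arranged as in 25.
   - Mesylation gives the C5 mesylate F5. Swern oxidation, which turns a primary triethylsilyl ether directly into the aldehyde and spares the secondary one, gives the C8 aldehyde F6.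
   - CrCl2 with catalytic NiCl2 at high dilution closes the ten-membered ring to the C8 carbinol F7.
   - As in steps 10–14, Dess–Martin oxidation gives the ketone F8, CBS reduction the 8S alcohol F9, Yamaguchi esterification the tiglate F10, and Stille coupling with Bu3SnCH2OH the C13 alcohol F11. Acetylation of F11 gives 26.

2. Step 19, the epoxide closure. The base may remove the C6 proton instead, and the resulting dienolate may expel the C5 mesylate (or the C13 acetate) by an E1cB pathway to an alkylidene butenolide; the anti arrangement of O–C4–C5–OMs may also be hard to reach in the ring. The fallback avoids a free alkoxide and a sulfonate. It sets out from alcohol 25: DDQ in wet CH2Cl2 removes the PMB group to give the 4,5-diol F12, and Mitsunobu cyclodehydration (PPh3, DIAD, toluene) activates the less hindered secondary C5 oxygen as the oxyphosphonium ion, which the tertiary C4 oxygen displaces with inversion. This gives epoxide 28, where the route is rejoined.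

3. Step 6, the site-selective hydroboration. The borane may also attack the C4 vinyl group or add twice, so that the two terminal alkenes are not told apart well enough. The fallback brings C8 in already oxidised, so that a second vinyl group never arises. It sets out from aldehyde 5.
   - (E)-But-2-en-1-yl N,N-diisopropylcarbamate is lithiated (n-BuLi with sparteine, the antipode that leads to the 1S,10R adduct being chosen), transmetallated with Ti(OiPr)4 and added to 5 (Hoppe homoaldol reaction) to give the anti (Z)-enol carbamate F13.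
   - Silylation (TESOTf, 2,6-lutidine) gives its triethylsilyl ether F14.
   - MeLi cleaves the carbamate to the lithium enolate, which on protonation gives aldehyde 11, where the route is rejoined (steps 4–7 are replaced).

Further compounds
F1 | step 16 | (3R,4S,7R)-7-[(4-methoxybenzyl)oxy]-3,7-dimethyl-1,4-bis[(triethylsilyl)oxy]non-8-ene | CC[Si](CC)(CC)OCC[C@@H](C)[C@@H](O[Si](CC)(CC)CC)CC[C@@](C)(OCc1ccc(OC)cc1)C=C
F2 | step 16 | (2R,5S,6R)-2-[(4-methoxybenzyl)oxy]-2,6-dimethyl-5,8-bis[(triethylsilyl)oxy]octanal | CC[Si](CC)(CC)OCC[C@@H](C)[C@@H](O[Si](CC)(CC)CC)CC[C@@](C)(OCc1ccc(OC)cc1)C=O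
F3 | step 16 | 3,4-dibromo-2-[(triisopropylsilyl)oxy]furan | CC(C)[Si](Oc1occ(Br)c1Br)(C(C)C)C(C)C
F4 | step 16 | 3,4-dibromo-5-{1-hydroxy-2-[(4-methoxybenzyl)oxy]-2,6-dimethyl-5,8-bis[(triethylsilyl)oxy]octyl}furan-2(5H)-one, threo adduct with C5 and C6 arranged as in 25 | CC[Si](CC)(CC)OCC[C@@H](C)[C@@H](O[Si](CC)(CC)CC)CC[C@@](C)(OCc1ccc(OC)cc1)[C@H](O)[C@H]1OC(=O)C(Br)=C1Br
F5 | step 16 | C5 methanesulfonate of F4 | CC[Si](CC)(CC)OCC[C@@H](C)[C@@H](O[Si](CC)(CC)CC)CC[C@@](C)(OCc1ccc(OC)cc1)[C@H](OS(C)(=O)=O)[C@H]1OC(=O)C(Br)=C1Br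
F6 | step 16 | C8 aldehyde from F5 (primary silyl ether oxidised) | O=CC[C@@H](C)[C@@H](O[Si](CC)(CC)CC)CC[C@@](C)(OCc1ccc(OC)cc1)[C@H](OS(C)(=O)=O)[C@H]1OC(=O)C(Br)=C1Br
F7 | step 16 | ten-membered 11-bromobutenolide C8 carbinol (both C8 epimers), C5 mesylate, C4 PMB ether, C1 triethylsilyl ether | OC1C[C@@H](C)[C@@H](O[Si](CC)(CC)CC)CC[C@@](C)(OCc2ccc(OC)cc2)[C@H](OS(C)(=O)=O)[C@H]2OC(=O)C(Br)=C12
F8 | step 16 | C8 ketone from F7 | O=C1C[C@@H](C)[C@@H](O[Si](CC)(CC)CC)CC[C@@](C)(OCc2ccc(OC)cc2)[C@H](OS(C)(=O)=O)[C@H]2OC(=O)C(Br)=C12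
F9 | step 16 | (8S)-alcohol from F8 | O[C@H]1C[C@@H](C)[C@@H](O[Si](CC)(CC)CC)CC[C@@](C)(OCc2ccc(OC)cc2)[C@H](OS(C)(=O)=O)[C@H]2OC(=O)C(Br)=C12
F10 | step 16 | C8 tiglate of F9 (26 with bromine in place of the acetoxymethyl group) | C/C=C(\C)C(=O)O[C@H]1C[C@@H](C)[C@@H](O[Si](CC)(CC)CC)CC[C@@](C)(OCc2ccc(OC)cc2)[C@H](OS(C)(=O)=O)[C@H]2OC(=O)C(Br)=C12
F11 | step 16 | C13 alcohol from F10 (26 lacking the acetyl group) | C/C=C(\C)C(=O)O[C@H]1C[C@@H](C)[C@@H](O[Si](CC)(CC)CC)CC[C@@](C)(OCc2ccc(OC)cc2)[C@H](OS(C)(=O)=O)[C@H]2OC(=O)C(CO)=C12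
F12 | step 19 | (1S,4R,5R,6S,8S,10R)-13-acetoxy-4,5-dihydroxy-8-[(E)-2-methylbut-2-enoyloxy]-1-[(triethylsilyl)oxy]germacr-7(11)-en-12,6-olide | C/C=C(\C)C(=O)O[C@H]1C[C@@H](C)[C@@H](O[Si](CC)(CC)CC)CC[C@@](C)(O)[C@H](O)[C@H]2OC(=O)C(COC(C)=O)=C12
F13 | step 6 | (1Z,3R,4S,7R)-4-hydroxy-7-[(4-methoxybenzyl)oxy]-3,7-dimethylnona-1,8-dien-1-yl N,N-diisopropylcarbamate | CC(C)N(C(C)C)C(=O)O/C=C\[C@@H](C)[C@@H](O)CC[C@@](C)(OCc1ccc(OC)cc1)C=C
F14 | step 6 | triethylsilyl ether of F13 | CC(C)N(C(C)C)C(=O)O/C=C\[C@@H](C)[C@@H](O[Si](CC)(CC)CC)CC[C@@](C)(OCc1ccc(OC)cc1)C=C
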